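**Retrosynthetic overview**

1. The target is reached from the permethylated quinone 22 by oxidation of the tetramethoxynaphthalene (unit A) with (NH4)2Ce(NO3)6, then cleavage of the three peri methyl ethers (O5, O5', O8') with BCl3.
2. The strategy rests on C3' of unit B, the CH3-bearing quinone carbon between C2' (which carries unit A) and the C4' carbonyl. It is treated as an inserted CH–CH3 unit: the quinone ring C1'–C2'–C3'–C4'–C4a'–C8a' is made by one-carbon expansion of the five-membered ring of 2-arylindane-1,3-dione 17 with the zinc carbenoid from 1,1-diiodoethane, forming C2'–C3' and C3'–C4' and breaking the old C2'–C4' bond.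
3. 17 comes from naphthaldehyde 11 and phthalide 15 by aldol–Dieckmann condensation; 15 comes from 2,5-dimethoxybenzyl alcohol by ortho-lithiation and carboxylation.
4. 11 comes from bromonaphthalene 9, whose trioxygenated ring is built on 4-bromo-3-methylanisole (through its 2-iodo derivative) by aryllithium addition to methyl semisquarate and thermal ring expansion; the bromine of the starting anisole marks C8 of unit A.
5. Ring order: trimethoxy ring of unit A (step 4), lactone ring of 15 (step 6), five-membered dione ring (step 7), six-membered quinone ring of unit B (step 8).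

Key step: step 8

Assumption: the target is drawn without a descriptor for the hindered aryl–quinone axis (C8–C2'), so the route is planned for the racemate; the naphthazarin tautomers of unit B are treated as one compound.

**Route**

Step 1
Reactants: 1 4-bromo-3-methylanisole
Product: 2 1-bromo-5-iodo-4-methoxy-2-methylbenzene (4-bromo-2-iodo-5-methylanisole)
Conditions: N-iodosuccinimide, CF3CO2H (cat.), MeCN, rt
Reagents that add atoms: N-iodosuccinimide, O=C1CCC(=O)N1I
Why: Electrophilic aromatic iodination goes to the only unhindered, doubly activated position (ortho to OMe and para to CH3), since the para position of the methoxy group is blocked by bromine.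

Step 2
Reactants: 3 dimethyl squarate
Product: 5 3-methoxycyclobut-3-ene-1,2-dione (methyl semisquarate), via hydroxycyclobutenone 4 (not isolated)
Conditions: LiAlH(OtBu)3, THF, −78 to −20 °C; aq. HCl; then conc. HCl (cat.), CH2Cl2, rt
Reagents that add atoms: water, O
Why: Mono-reduction of one squarate carbonyl by the bulky monohydride, then acid-promoted allylic transposition (ionisation of the carbinol to a methoxy-stabilised cyclobutenyl cation, capture of water at the methoxy-bearing terminus and loss of methanol), is the standard conversion of a dialkyl squarate into an alkyl semisquarate.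

Step 3
Reactants: 2 1-bromo-5-iodo-4-methoxy-2-methylbenzene; 5 3-methoxycyclobut-3-ene-1,2-dione
Product: 7 4-(5-bromo-2-methoxy-4-methylphenyl)-4-hydroxy-3-methoxycyclobut-2-en-1-one (racemic), via aryllithium 6 (not isolated)
Conditions: n-BuLi (1.0 equiv), THF, −78 °C; add to 5, THF, −78 °C; aq. NH4Cl, −78 °C
Reagents that add atoms: none
Why: Iodine–lithium exchange is much faster than bromine–lithium exchange at −78 °C, and the aryllithium adds 1,2 to the ketone-like carbonyl next to the methoxy-bearing carbon (the other carbonyl is deactivated as a vinylogous ester), which is the usual regiochemistry of organolithium addition to alkoxycyclobutenediones; the racemic carbinol centre is destroyed in step 4.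

Step 4
Reactants: 7 4-(5-bromo-2-methoxy-4-methylphenyl)-4-hydroxy-3-methoxycyclobut-2-en-1-one
Product: 9 1-bromo-4,5,6,8-tetramethoxy-2-methylnaphthalene, via naphthalene-1,4-diol 8 (not isolated)
Conditions: degassed p-xylene, 140 °C; then solvent exchange, Me2SO4, K2CO3, acetone, reflux (Ar)
Reagents that add atoms: dimethyl sulfate, COS(=O)(=O)OC
Why: In a Moore-type thermal rearrangement, 4π ring opening with outward rotation of the hydroxyl gives an aryl vinylketene that closes by 6π electrocyclisation onto the free ortho carbon and tautomerises to the naphthalene-1,4-diol, which is trapped by Williamson O-methylation before it can be oxidised.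

Step 5
Reactants: 9 1-bromo-4,5,6,8-tetramethoxy-2-methylnaphthalene
Product: 11 4,5,6,8-tetramethoxy-2-methylnaphthalene-1-carbaldehyde, via naphthyllithium 10 (not isolated)
Conditions: n-BuLi, THF, −78 °C; DMF, −78 °C to rt; 1 M HCl
Reagents that add atoms: N,N-dimethylformamide, CN(C)C=O
Why: Bromine–lithium exchange followed by formylation with DMF (Bouveault-type aldehyde synthesis) places the formyl group exactly at the carbon marked by the bromine carried from compound 1.

Step 6
Reactants: 12 2,5-dimethoxybenzyl alcohol
Product: 15 4,7-dimethoxyisobenzofuran-1(3H)-one (4,7-dimethoxyphthalide), via dilithio alkoxide 13 (not isolated), via hydroxy acid 14 (not isolated)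
Conditions: n-BuLi (2.2 equiv), TMEDA, Et2O/hexane, 0 °C to rt; CO2; 2 M HCl
Reagents that add atoms: carbon dioxide, O=C=O
Why: Directed ortho-lithiation at the position flanked by the lithium alkoxide arm and a methoxy group, carboxylation and acid-promoted lactonisation give the phthalide.

Step 7
Reactants: 11 4,5,6,8-tetramethoxy-2-methylnaphthalene-1-carbaldehyde; 15 4,7-dimethoxyisobenzofuran-1(3H)-one
Product: 17 4,7-dimethoxy-2-(4,5,6,8-tetramethoxy-2-methylnaphthalen-1-yl)indane-1,3-dione, via arylidenephthalide 16 (not isolated)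
Conditions: NaOMe, MeOH, ethyl propionate, reflux; then aq. HCl
Reagents that add atoms: none
Why: In the classical phthalide–aldehyde condensation, aldol addition and dehydration give the arylidenephthalide, methoxide opens the lactone to a keto ester enolate and Dieckmann closure gives the 2-arylindane-1,3-dione, whose very stable enolate drives the sequence.

Step 8
Reactants: 17 4,7-dimethoxy-2-(4,5,6,8-tetramethoxy-2-methylnaphthalen-1-yl)indane-1,3-dione; 18 1,1-diiodoethane
Product: 22 5,8-dimethoxy-3-methyl-2-(4,5,6,8-tetramethoxy-2-methylnaphthalen-1-yl)naphthalene-1,4-dione (racemic about the aryl–quinone axis), via ethylzinc enolate 19 (not isolated), via 2,3-dihydro-1,4-dione 20 (not isolated), via hydroquinone 21 (not isolated)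
Conditions: Et2Zn (5 equiv), CH2Cl2, 0 °C; CH3CHI2 (5 equiv), 0 °C to rt; 1 M HCl, air
Reagents that add atoms: none
Why: Proposed new method: Et2Zn deprotonates the acidic dione to the ethylzinc enolate 19, which attacks the carbenoid EtZnCH(CH3)I at carbon to put a CH(CH3)–Zn unit on C2'; this organozinc adds 3-exo-trig to one flanking carbonyl to give a donor–acceptor cyclopropanolate, and cleavage of the original C2'–C(=O) bond releases a zinc enolate stabilised by the aryl group and the second carbonyl, so that C2'–C3' and C3'–C4' are formed and the five-membered ring becomes six-membered. The closest known reaction types are the zinc-carbenoid chain extension of β-keto esters and β-diketones, which with 1,1-diiodoethane gives methyl-branched 1,4-dicarbonyl compounds, and the radical Dowd–Beckwith ring expansion, and neither has been shown on a cyclic 1,3-dione carrying a di-ortho-substituted aryl group at C2. The six-membered ring is therefore closed by ring expansion (formation of a three-membered ring and fragmentation of the shared bond) and not by a direct cyclisation. The two sp3 centres of 20 are transient, because acid work-up gives the 2,3-dihydro-1,4-dione, this enolises to hydroquinone 21 and air oxidises it to the quinone, so that only the racemic aryl–quinone axis remains. The step needs C- rather than O-alkylation and a single insertion: the covalent zinc enolate reacts at carbon, the two carbonyls are equivalent by symmetry so that either insertion gives the same product, and the enolate formed after fragmentation has no pathway to a second fragmentation. Excess carbenoid is planned because both faces of C2' are screened by the ortho methyl group and the peri methoxy group of the perpendicular naphthyl ring.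

Step 9
Reactants: 22 5,8-dimethoxy-3-methyl-2-(4,5,6,8-tetramethoxy-2-methylnaphthalen-1-yl)naphthalene-1,4-dione
Product: 23 8-(5,8-dimethoxy-3-methyl-1,4-dioxo-1,4-dihydronaphthalen-2-yl)-3,5-dimethoxy-7-methylnaphthalene-1,4-dione (the 5,5',8'-tri-O-methyl ether of the target)
Conditions: (NH4)2Ce(NO3)6 (2.5 equiv), MeCN/H2O, 0 °C
Reagents that add atoms: water, O
Why: Oxidative demethylation by tetravalent cerium converts the only para-dimethoxy pair of the electron-rich naphthalene (C5/C8) into the 1,4-quinone and keeps the C6 methoxy group as the vinylogous ester (C3 of unit A), while the dimethoxybenzo ring of unit B is deactivated by its two quinone carbonyls.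

Step 10
Reactants: 23 8-(5,8-dimethoxy-3-methyl-1,4-dioxo-1,4-dihydronaphthalen-2-yl)-3,5-dimethoxy-7-methylnaphthalene-1,4-dione
Product: 24 8'-hydroxy-3-methoxy isodiospyrin (target, racemic about the axis)
Conditions: BCl3 (excess), CH2Cl2, −78 to 0 °C; H2O
Reagents that add atoms: none
Why: In this chelation-controlled Lewis acid ether cleavage, BCl3 bridges each quinone carbonyl and its peri methoxy oxygen in a six-membered chelate and chloride removes the methyl group, while the C3 vinylogous ester methoxy group, which cannot form such a chelate, should survive at low temperature.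

**Compound list**

1 | 4-bromo-3-methylanisole | COc1ccc(Br)c(C)c1 | starting material
2 | 1-bromo-5-iodo-4-methoxy-2-methylbenzene | COc1cc(C)c(Br)cc1I | intermediate
3 | dimethyl squarate (3,4-dimethoxycyclobut-3-ene-1,2-dione) | COC1=C(OC)C(=O)C1=O | starting material
4 | 4-hydroxy-2,3-dimethoxycyclobut-2-en-1-one (racemic) | COC1=C(OC)C(O)C1=O | intermediate
5 | 3-methoxycyclobut-3-ene-1,2-dione | COC1=CC(=O)C1=O | intermediate
6 | (5-bromo-2-methoxy-4-methylphenyl)lithium | [Li]c1cc(Br)c(C)cc1OC | intermediate
7 | 4-(5-bromo-2-methoxy-4-methylphenyl)-4-hydroxy-3-methoxycyclobut-2-en-1-one (racemic) | COC1=CC(=O)C1(O)c1cc(Br)c(C)cc1OC | intermediate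
8 | 5-bromo-2,8-dimethoxy-6-methylnaphthalene-1,4-diol | COc1cc(C)c(Br)c2c(O)cc(OC)c(O)c12 | intermediate
9 | 1-bromo-4,5,6,8-tetramethoxy-2-methylnaphthalene | COc1cc(C)c(Br)c2c(OC)cc(OC)c(OC)c12 | intermediate
10 | (4,5,6,8-tetramethoxy-2-methylnaphthalen-1-yl)lithium | COc1cc(C)c([Li])c2c(OC)cc(OC)c(OC)c12 | intermediate
11 | 4,5,6,8-tetramethoxy-2-methylnaphthalene-1-carbaldehyde | COc1cc(C)c(C=O)c2c(OC)cc(OC)c(OC)c12 | intermediate
12 | 2,5-dimethoxybenzyl alcohol | COc1ccc(OC)c(CO)c1 | starting material
13 | lithium (2-lithio-3,6-dimethoxyphenyl)methanolate | [Li]OCc1c(OC)ccc(OC)c1[Li] | intermediate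
14 | 2-(hydroxymethyl)-3,6-dimethoxybenzoic acid | OCc1c(OC)ccc(OC)c1C(=O)O | intermediate
15 | 4,7-dimethoxyisobenzofuran-1(3H)-one | COc1ccc(OC)c2c1COC2=O | intermediate
16 | (Z)-4,7-dimethoxy-3-[(4,5,6,8-tetramethoxy-2-methylnaphthalen-1-yl)methylidene]isobenzofuran-1(3H)-one (Z expected, geometry of no consequence) | O=C1O/C(=C\c2c(C)cc(OC)c3c(OC)c(OC)cc(OC)c23)c2c(OC)ccc(OC)c12 | intermediate
17 | 4,7-dimethoxy-2-(4,5,6,8-tetramethoxy-2-methylnaphthalen-1-yl)indane-1,3-dione | O=C1C(c2c(C)cc(OC)c3c(OC)c(OC)cc(OC)c23)C(=O)c2c(OC)ccc(OC)c12 | intermediate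
18 | 1,1-diiodoethane | CC(I)I | starting material
19 | ethylzinc enolate of 17 (ethyl[4,7-dimethoxy-3-oxo-2-(4,5,6,8-tetramethoxy-2-methylnaphthalen-1-yl)-3H-inden-1-olato]zinc) | CC[Zn]OC1=C(c2c(C)cc(OC)c3c(OC)c(OC)cc(OC)c23)C(=O)c2c(OC)ccc(OC)c12 | intermediate
20 | 5,8-dimethoxy-3-methyl-2-(4,5,6,8-tetramethoxy-2-methylnaphthalen-1-yl)-2,3-dihydronaphthalene-1,4-dione (mixture of diastereomers, both centres erased on oxidation) | CC1C(c2c(C)cc(OC)c3c(OC)c(OC)cc(OC)c23)C(=O)c2c(OC)ccc(OC)c2C1=O | intermediate
21 | 5,8-dimethoxy-3-methyl-2-(4,5,6,8-tetramethoxy-2-methylnaphthalen-1-yl)naphthalene-1,4-diol | Cc1c(O)c2c(OC)ccc(OC)c2c(O)c1-c1c(C)cc(OC)c2c(OC)c(OC)cc(OC)c12 | intermediate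
22 | 5,8-dimethoxy-3-methyl-2-(4,5,6,8-tetramethoxy-2-methylnaphthalen-1-yl)naphthalene-1,4-dione (racemic axis) | CC1=C(c2c(C)cc(OC)c3c(OC)c(OC)cc(OC)c23)C(=O)c2c(OC)ccc(OC)c2C1=O | intermediate
23 | 8-(5,8-dimethoxy-3-methyl-1,4-dioxo-1,4-dihydronaphthalen-2-yl)-3,5-dimethoxy-7-methylnaphthalene-1,4-dione (racemic axis) | COC1=CC(=O)c2c(C3=C(C)C(=O)c4c(OC)ccc(OC)c4C3=O)c(C)cc(OC)c2C1=O | intermediate
24 | 8'-hydroxy-3-methoxy isodiospyrin (racemic axis) | COC1=CC(=O)c2c(C3=C(C)C(=O)c4c(O)ccc(O)c4C3=O)c(C)cc(O)c2C1=O | target

**Step count and risks**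

Total step count: 10. Longest linear sequence: 8 steps (steps 1, 3, 4, 5, 7, 8, 9, 10).

Steps most likely to fail:

Step 8 (one-carbon insertion). C-alkylation of the highly stabilised enolate, screened on both faces by the naphthyl ortho and peri substituents, may be slower than decomposition of the secondary carbenoid, or alkylation may take place at oxygen, so that no ring expansion occurs. The fallback uses known cyclobutenedione chemistry; it sets out from bromonaphthalene 9 and dimethyl squarate 3 and returns to the route at hydroquinone 21. Compound 9 is lithiated (n-BuLi, THF, −78 °C) to 10, which is added to 3, and the alkoxide is silylated in the flask with Me3SiCl to give 2,3-dimethoxy-4-(4,5,6,8-tetramethoxy-2-methylnaphthalen-1-yl)-4-(trimethylsilyloxy)cyclobut-2-en-1-one F1. MeLi adds 1,2 to the remaining vinylogous ester carbonyl to give 2,3-dimethoxy-1-methyl-4-(4,5,6,8-tetramethoxy-2-methylnaphthalen-1-yl)-4-(trimethylsilyloxy)cyclobut-2-en-1-ol F2. Aqueous HCl converts this, by two allylic transpositions, into 3-methyl-4-(4,5,6,8-tetramethoxy-2-methylnaphthalen-1-yl)cyclobut-3-ene-1,2-dione F3. (2,5-Dimethoxyphenyl)lithium F4, made from 1,4-dimethoxybenzene with n-BuLi and TMEDA, is added at −78 °C to give 4-(2,5-dimethoxyphenyl)-4-hydroxy-3-methyl-2-(4,5,6,8-tetramethoxy-2-methylnaphthalen-1-yl)cyclobut-2-en-1-one F5, possibly with its regioisomer 4-(2,5-dimethoxyphenyl)-4-hydroxy-2-methyl-3-(4,5,6,8-tetramethoxy-2-methylnaphthalen-1-yl)cyclobut-2-en-1-one F6; both converge because the 5,8-dimethoxy benzo ring is symmetric. Thermolysis in xylene (Moore-type rearrangement) gives hydroquinone 21, and air oxidation then gives 22.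

Step 7 (phthalide–aldehyde condensation). Aldol addition of the phthalide anion to the hindered, electron-rich aldehyde may be slow and reversible, so that retro-aldol and alkoxide-induced disproportionation of the aldehyde compete with dehydration. The fallback sets out from phthalide 15 and aldehyde 11 and returns at arylidenephthalide 16, replacing the aldol step by an irreversible olefination. Radical bromination of 15 (N-bromosuccinimide, AIBN, PhCF3, reflux) gives 3-bromo-4,7-dimethoxyisobenzofuran-1(3H)-one F7. Michaelis–Arbuzov reaction with P(OMe)3 gives dimethyl (4,7-dimethoxy-3-oxo-1,3-dihydroisobenzofuran-1-yl)phosphonate F8. Horner–Wadsworth–Emmons reaction of F8 with 11 (LiN(SiMe3)2, THF) gives 16, which is isolated and rearranged to 17 with NaOMe in MeOH.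

Step 10 (selective demethylation). The C3 vinylogous ester methyl group may be lost together with the peri ethers, or the third peri ether may be cleaved incompletely, giving mixtures of partially methylated products. The fallback sets out from 23 and returns at target 24 by removing the need for selectivity in the cleavage. Excess BBr3 (CH2Cl2, −78 °C to rt) cleaves all four ethers to give 8-(5,8-dihydroxy-3-methyl-1,4-dioxo-1,4-dihydronaphthalen-2-yl)-3,5-dihydroxy-7-methylnaphthalene-1,4-dione F9. Heating F9 in MeOH with catalytic HCl etherifies only the acidic 3-hydroxyquinone (a vinylogous acid), the chelated peri phenols being inert, and gives 24.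

**Further compounds**

F1 | step 8 | 2,3-dimethoxy-4-(4,5,6,8-tetramethoxy-2-methylnaphthalen-1-yl)-4-(trimethylsilyloxy)cyclobut-2-en-1-one (racemic) | COC1=C(OC)C(O[Si](C)(C)C)(c2c(C)cc(OC)c3c(OC)c(OC)cc(OC)c23)C1=O
F2 | step 8 | 2,3-dimethoxy-1-methyl-4-(4,5,6,8-tetramethoxy-2-methylnaphthalen-1-yl)-4-(trimethylsilyloxy)cyclobut-2-en-1-ol (mixture of diastereomers) | COC1=C(OC)C(O[Si](C)(C)C)(c2c(C)cc(OC)c3c(OC)c(OC)cc(OC)c23)C1(C)O
F3 | step 8 | 3-methyl-4-(4,5,6,8-tetramethoxy-2-methylnaphthalen-1-yl)cyclobut-3-ene-1,2-dione | CC1=C(c2c(C)cc(OC)c3c(OC)c(OC)cc(OC)c23)C(=O)C1=O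
F4 | step 8 | (2,5-dimethoxyphenyl)lithium | [Li]c1cc(OC)ccc1OC
F5 | step 8 | 4-(2,5-dimethoxyphenyl)-4-hydroxy-3-methyl-2-(4,5,6,8-tetramethoxy-2-methylnaphthalen-1-yl)cyclobut-2-en-1-one (racemic) | CC1=C(c2c(C)cc(OC)c3c(OC)c(OC)cc(OC)c23)C(=O)C1(O)c1cc(OC)ccc1OC
F6 | step 8 | 4-(2,5-dimethoxyphenyl)-4-hydroxy-2-methyl-3-(4,5,6,8-tetramethoxy-2-methylnaphthalen-1-yl)cyclobut-2-en-1-one (racemic) | CC1=C(c2c(C)cc(OC)c3c(OC)c(OC)cc(OC)c23)C(O)(c2cc(OC)ccc2OC)C1=O
F7 | step 7 | 3-bromo-4,7-dimethoxyisobenzofuran-1(3H)-one (racemic) | COc1ccc(OC)c2c1C(Br)OC2=O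
F8 | step 7 | dimethyl (4,7-dimethoxy-3-oxo-1,3-dihydroisobenzofuran-1-yl)phosphonate (racemic) | COc1ccc(OC)c2c1C(OC2=O)P(=O)(OC)OC
F9 | step 10 | 8-(5,8-dihydroxy-3-methyl-1,4-dioxo-1,4-dihydronaphthalen-2-yl)-3,5-dihydroxy-7-methylnaphthalene-1,4-dione (racemic axis) | OC1=CC(=O)c2c(C3=C(C)C(=O)c4c(O)ccc(O)c4C3=O)c(C)cc(O)c2C1=O
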